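**Retrosynthetic overview**
- The target comes from its 6,7,15-triacetate by selective methanolysis of the primary allylic acetate.
- Key step: both C–O bonds (C6β–OAc and C7α–OAc) are made at once by an iodine(III) anti-1,2-diacetoxylation of a ring-B 6,8-diene.
- The diene comes from a 7-oxo-Δ8 enone (dienyl triflate, Pd/formate reduction), and the enone from allylic oxidation of the Δ8(9) alkene.
- The Δ8(9) enoate comes from thermodynamic dehydration of the C8 alcohol, after HWE olefination of the methyl ketone obtained by trimming the side chain of (−)-sclareol.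
- No ring is built: rings A and B (trans-decalin, C5 and C10) are bought intact with sclareol.

Assumption: the SMILES is read as the normal-labdane enantiomer (5S,6S,7S,10S), i.e. 6β,7α-diacetoxylabda-8,13E-dien-15-ol, the same series as natural (−)-sclareol.

**Step 1**
Reactants: 1 (−)-sclareol
Product: 3 8α-hydroxy-14,15-dinorlabdan-13-one, via tetrol 2 (not isolated)
Conditions: OsO4 (1 mol %), NaIO4 (3.5 equiv), 2,6-lutidine, dioxane–H2O 3:1, rt
Reagents that add atoms: none
Why: Lemieux–Johnson dihydroxylation/periodate cleavage of the vinyl carbinol removes C14 and C15 and turns the tertiary C13–OH into the methyl ketone without touching the ring stereocentres.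

**Step 2**
Reactants: 3 8α-hydroxy-14,15-dinorlabdan-13-one; 4 triethyl phosphonoacetate
Product: 5 ethyl (13E)-8α-hydroxylabd-13-en-15-oate
Conditions: NaH (2.5 equiv), 4 (2.5 equiv), DME, 0 → 70 °C; E isomer separated on SiO2
Reagents that add atoms: triethyl phosphonoacetate, CCOC(=O)CP(=O)(OCC)OCC
Why: Horner–Wadsworth–Emmons olefination of the methyl ketone gives the trisubstituted enoate with the ester trans to the larger chain (expected E:Z about 4:1), and the minor Z isomer is removed by chromatography.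

**Step 3**
Reactants: 5 ethyl (13E)-8α-hydroxylabd-13-en-15-oate
Product: 6 ethyl (13E)-labda-8,13-dien-15-oate
Conditions: TsOH·H2O (10 mol %), toluene, 90 °C
Reagents that add atoms: none
Why: acid-catalysed E1 dehydration under equilibrating conditions funnels the C8 cation and the kinetic Δ7/Δ8(17) alkenes to the tetrasubstituted Δ8(9) olefin, while the electron-poor enoate neither ionises nor traps the cation.

**Step 4**
Reactants: 6 ethyl (13E)-labda-8,13-dien-15-oate; 7 chromium trioxide
Product: 8 ethyl (13E)-7-oxolabda-8,13-dien-15-oate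
Conditions: CrO3, 3,5-dimethylpyrazole (12 equiv each), CH2Cl2, −20 °C
Reagents that add atoms: chromium trioxide, O=[Cr](=O)=O
Why: Salmond-type allylic C–H oxidation takes the ring C7 methylene (axial C–H aligned with the Δ8 π bond) in preference to the shielded C11 and the deactivated enoate chain, as is usual for labd-8-enes and drim-8-enes.

**Step 5**
Reactants: 8 ethyl (13E)-7-oxolabda-8,13-dien-15-oate; 9 N-phenylbis(trifluoromethanesulfonimide)
Product: 11 ethyl (13E)-7-(trifluoromethanesulfonyloxy)labda-6,8,13-trien-15-oate, via potassium dienolate 10 (not isolated)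
Conditions: KHMDS (1.1 equiv), THF, −78 °C; then PhNTf2, −78 → 0 °C
Reagents that add atoms: N-phenylbis(trifluoromethanesulfonimide), FC(F)(F)S(=O)(=O)N(c1ccccc1)S(=O)(=O)C(F)(F)F
Why: kinetic α′-deprotonation of the enone at C6 (more acidic than the γ-hydrogens of the enoate) gives the cross-conjugated dienolate, which is O-sulfonylated (enol triflate formation).

**Step 6**
Reactants: 11 ethyl (13E)-7-(trifluoromethanesulfonyloxy)labda-6,8,13-trien-15-oate
Product: 12 ethyl (13E)-labda-6,8,13-trien-15-oate
Conditions: Pd(OAc)2 (5 mol %), PPh3 (10 mol %), HCO2H, n-Bu3N, DMF, 60 °C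
Reagents that add atoms: none
Why: Pd-catalysed formate reduction of the dienyl triflate (Cacchi reduction: oxidative addition, decarboxylation of formate, C–H reductive elimination) gives the homoannular 6,8-diene and leaves the enoate alone.

**Step 7**
Reactants: 12 ethyl (13E)-labda-6,8,13-trien-15-oate; 13 acetic anhydride
Product: 15 (13E)-labda-6,8,13-trien-15-yl acetate, via dienol 14 (not isolated)
Conditions: DIBAL-H (2.4 equiv), CH2Cl2, −78 °C; then pyridine, DMAP, Ac2O, −78 °C → rt
Reagents that add atoms: acetic anhydride, CC(=O)OC(C)=O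
Why: 1,2-reduction of the enoate by DIBAL-H gives the allylic aluminium alkoxide, which is acetylated in the same flask, so the acid-sensitive dienol is never handled and the Δ13 alkene enters the key step deactivated as an allylic acetate.

**Step 8**
Reactants: 15 (13E)-labda-6,8,13-trien-15-yl acetate; 16 (diacetoxyiodo)benzene
Product: 19 (13E)-labda-8,13-diene-6β,7α,15-triyl triacetate, via iodane adduct 17 (not isolated), via acetoxonium ion 18 (not isolated)
Conditions: PhI(OAc)2 (1.05 equiv), BF3·OEt2 (10 mol %), AcOH/Ac2O (anhydrous), CH2Cl2, −40 → −15 °C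
Reagents that add atoms: (diacetoxyiodo)benzene, CC(=O)OI(OC(C)=O)c1ccccc1
Why: Proposed new method: a BF3-activated PhI(OAc)2 anti-1,2-diacetoxylation of a ring-fused homoannular diene whose far terminus (C9) is fully substituted (closest known reaction type: the anhydrous Prévost-type PhI(OAc)2/BF3 diacetoxylation of simple alkenes and iodine(III) 1,2-diacetoxylation of terminal 1,3-dienes); the iodane adds to C6 from the open α face (the β face is blocked by the axial C4β and C10 methyls), acetate captures the allyl cation at C7 anti (β) instead of at the neopentyl-like C9 to give 17, the 7β-acetate then displaces the hypernucleofugal PhI at C6 from the β face to form the cis-fused acetoxonium ion 18 (this intramolecular step makes the hindered axial C6β–O bond), and acetate opens 18 at the allylic C7 with inversion from the α face to give the trans-diaxial 6β,7α-diacetate.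

**Step 9**
Reactants: 19 (13E)-labda-8,13-diene-6β,7α,15-triyl triacetate
Product: 20 (13E)-labda-8,13-diene-6β,7α,15-triol 6,7-diacetate (target, CNP0187815.1)
Conditions: K2CO3 (0.2 equiv), MeOH, 0 °C, TLC control
Reagents that add atoms: none
Why: base-catalysed transesterification (methanolysis) removes the unhindered primary allylic acetate much faster than the axial 6β-acetate (flanked by two syn-axial methyls) and the hindered secondary 7α-acetate.

**Compound list**
1 | (−)-sclareol, (13R)-labd-14-ene-8α,13-diol (5S,8R,9R,10S,13R) | C1C[C@@](C)(O)[C@H](CC[C@@](C)(O)C=C)[C@@]2(C)CCCC(C)(C)[C@H]12 | starting material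
2 | (13R)-labdane-8α,13,14,15-tetrol (C14 epimers) | C1C[C@@](C)(O)[C@H](CC[C@@](C)(O)C(O)CO)[C@@]2(C)CCCC(C)(C)[C@H]12 | intermediate
3 | 8α-hydroxy-14,15-dinorlabdan-13-one (5S,8R,9R,10S) | C1C[C@@](C)(O)[C@H](CCC(C)=O)[C@@]2(C)CCCC(C)(C)[C@H]12 | intermediate
4 | triethyl phosphonoacetate | CCOC(=O)CP(=O)(OCC)OCC | starting material
5 | ethyl (13E)-8α-hydroxylabd-13-en-15-oate (5S,8R,9R,10S) | C1C[C@@](C)(O)[C@H](CC/C(C)=C/C(=O)OCC)[C@@]2(C)CCCC(C)(C)[C@H]12 | intermediate
6 | ethyl (13E)-labda-8,13-dien-15-oate (5S,10S) | C1CC(C)=C(CC/C(C)=C/C(=O)OCC)[C@@]2(C)CCCC(C)(C)[C@H]12 | intermediate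
7 | chromium trioxide | O=[Cr](=O)=O | starting material
8 | ethyl (13E)-7-oxolabda-8,13-dien-15-oate (5S,10S) | C1C(=O)C(C)=C(CC/C(C)=C/C(=O)OCC)[C@@]2(C)CCCC(C)(C)[C@H]12 | intermediate
9 | N-phenylbis(trifluoromethanesulfonimide) | FC(F)(F)S(=O)(=O)N(c1ccccc1)S(=O)(=O)C(F)(F)F | starting material
10 | potassium (13E)-15-ethoxy-15-oxolabda-6,8,13-trien-7-olate (5S,10S) | C1=C([O-])C(C)=C(CC/C(C)=C/C(=O)OCC)[C@@]2(C)CCCC(C)(C)[C@H]12.[K+] | intermediate
11 | ethyl (13E)-7-(trifluoromethanesulfonyloxy)labda-6,8,13-trien-15-oate (5S,10S) | C1=C(OS(=O)(=O)C(F)(F)F)C(C)=C(CC/C(C)=C/C(=O)OCC)[C@@]2(C)CCCC(C)(C)[C@H]12 | intermediate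
12 | ethyl (13E)-labda-6,8,13-trien-15-oate (5S,10S) | C1=CC(C)=C(CC/C(C)=C/C(=O)OCC)[C@@]2(C)CCCC(C)(C)[C@H]12 | intermediate
13 | acetic anhydride | CC(=O)OC(C)=O | starting material
14 | (13E)-labda-6,8,13-trien-15-ol (5S,10S), present as its aluminium alkoxide | C1=CC(C)=C(CC/C(C)=C/CO)[C@@]2(C)CCCC(C)(C)[C@H]12 | intermediate
15 | (13E)-labda-6,8,13-trien-15-yl acetate (5S,10S) | C1=CC(C)=C(CC/C(C)=C/COC(C)=O)[C@@]2(C)CCCC(C)(C)[C@H]12 | intermediate
16 | (diacetoxyiodo)benzene | CC(=O)OI(OC(C)=O)c1ccccc1 | starting material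
17 | (13E)-7β-acetoxy-6α-[acetoxy(phenyl)-λ3-iodanyl]labda-8,13-dien-15-yl acetate | CC(=O)OI(c1ccccc1)[C@H]1[C@H](OC(C)=O)C(C)=C(CC/C(C)=C/COC(C)=O)[C@@]2(C)CCCC(C)(C)[C@H]12 | intermediate
18 | 6β,7β-(2-methyl-1,3-dioxolan-2-ylium) ion of (13E)-labda-8,13-dien-15-yl acetate, acetate salt (cis-fused on the β face) | CC1=[O+][C@@H]2[C@H](O1)C(C)=C(CC/C(C)=C/COC(C)=O)[C@@]3(C)CCCC(C)(C)[C@H]23.CC(=O)[O-] | intermediate
19 | (13E)-labda-8,13-diene-6β,7α,15-triyl triacetate (5S,6S,7S,10S) | CC(=O)O[C@@H]1[C@@H](OC(C)=O)C(C)=C(CC/C(C)=C/COC(C)=O)[C@@]2(C)CCCC(C)(C)[C@H]12 | intermediate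
20 | (13E)-6β,7α-diacetoxylabda-8,13-dien-15-ol (5S,6S,7S,10S) | CC(=O)O[C@@H]1[C@@H](OC(C)=O)C(C)=C(CC/C(C)=C/CO)[C@@]2(C)CCCC(C)(C)[C@H]12 | target

**Total step count:** 9. **Longest linear sequence:** 9 (fully linear from sclareol).

**Three steps most likely to fail**

Step 8 (the proposed new diacetoxylation). Risks are 1,4-addition through C9, syn delivery of the first acetate, attack of the iodane on the wrong alkene, or acid isomerisation of the diene. The fallback uses known chemistry, sets out from 15 and comes back at 19. NBS in wet DME at 0 °C puts bromine on C6 from the α face and water on the allylic C7 anti, giving (13E)-6α-bromo-7β-hydroxylabda-8,13-dien-15-yl acetate F1. K2CO3 in MeOH closes the trans-bromohydrin to the β-epoxide and removes the primary acetate, giving (13E)-6β,7β-epoxylabda-8,13-dien-15-ol F2. Buffered acetic acid (AcOH, NaOAc, rt) opens the vinyl epoxide at the allylic C7 with inversion (trans-diaxial) to (13E)-7α-acetoxylabda-8,13-diene-6β,15-diol F3. Ac2O, DMAP and pyridine then acetylate both free hydroxyls to give 19.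

Step 3 (regioselectivity of the dehydration). The equatorial 8α-OH gives Δ8(17) and Δ7 kinetically, and the Δ8(9):Δ7 ratio at equilibrium may be poor. The fallback sets out from 5 and comes back at 8, bypassing 6 and step 4. SOCl2/pyridine at −78 °C eliminates towards the methyl group (the only anti hydrogen for an equatorial leaving group) to give ethyl (13E)-labda-8(17),13-dien-15-oate F4. Catalytic SeO2 with t-BuOOH hydroxylates the ring allylic position from the α face to give ethyl (13E)-7α-hydroxylabda-8(17),13-dien-15-oate F5. Dess–Martin periodinane gives ethyl (13E)-7-oxolabda-8(17),13-dien-15-oate F6, and DBU moves the exocyclic double bond into the ring to give the conjugated enone 8.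

Step 5 (site-selective enolisation). The C6 hydrogens sit next to the axial C4/C10 methyls, and γ-deprotonation at C11 or of the enoate could compete. The fallback sets out from 6 and comes back at 12, bypassing 8 and 11. Wohl–Ziegler bromination (NBS, cat. AIBN, cyclohexane, reflux) at the ring allylic C7 gives ethyl (13E)-7ξ-bromolabda-8,13-dien-15-oate F7. Dehydrobromination (LiBr, Li2CO3, DMF, 100 °C, as in the sterol Δ5 → 5,7-diene process) then gives diene 12.

**Further compounds**
F1 | step 8 | (13E)-6α-bromo-7β-hydroxylabda-8,13-dien-15-yl acetate | Br[C@H]1[C@H](O)C(C)=C(CC/C(C)=C/COC(C)=O)[C@@]2(C)CCCC(C)(C)[C@H]12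
F2 | step 8 | (13E)-6β,7β-epoxylabda-8,13-dien-15-ol | O1[C@@H]2[C@H]1C(C)=C(CC/C(C)=C/CO)[C@@]3(C)CCCC(C)(C)[C@H]23
F3 | step 8 | (13E)-7α-acetoxylabda-8,13-diene-6β,15-diol | O[C@@H]1[C@@H](OC(C)=O)C(C)=C(CC/C(C)=C/CO)[C@@]2(C)CCCC(C)(C)[C@H]12
F4 | step 3 | ethyl (13E)-labda-8(17),13-dien-15-oate | C1CC(=C)[C@H](CC/C(C)=C/C(=O)OCC)[C@@]2(C)CCCC(C)(C)[C@H]12
F5 | step 3 | ethyl (13E)-7α-hydroxylabda-8(17),13-dien-15-oate | C1[C@@H](O)C(=C)[C@H](CC/C(C)=C/C(=O)OCC)[C@@]2(C)CCCC(C)(C)[C@H]12
F6 | step 3 | ethyl (13E)-7-oxolabda-8(17),13-dien-15-oate | C1C(=O)C(=C)[C@H](CC/C(C)=C/C(=O)OCC)[C@@]2(C)CCCC(C)(C)[C@H]12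
F7 | step 5 | ethyl (13E)-7ξ-bromolabda-8,13-dien-15-oate (C7 epimers) | C1C(Br)C(C)=C(CC/C(C)=C/C(=O)OCC)[C@@]2(C)CCCC(C)(C)[C@H]12
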